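## Retrosynthetic overview

1. Target 16 ⇒ Heck reaction (acrolein) on aryl iodide 15 ⇒ phenol-tolerant Mitsunobu esterification of alcohol 14.
2. 14 ⇒ acid-mediated, trans-selective O1–C2 closure of p-hydroxybenzyl alcohol 13 (C2 set by C3); the C2–aryl bond comes from aryl Grignard 11 + lactol 8.
3. 8 ⇒ ozonolysis of o-(pentenyl)phenol 7; its C3–C3a bond and C3 stereocentre come from an aromatic Claisen [3,3] rearrangement of aryl allyl ether 6 with 1,3-chirality transfer.
4. 6 ⇒ ethyl (S)-lactate 1 + 4-iodo-2-methoxyphenol 2 (Mitsunobu inversion, one-pot DIBAL/HWE, DIBAL).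
5. Ring order: both benzene rings are bought; the dihydrofuran is the only ring made (as a lactol in step 5, final closure in step 8).

Assumption: the SMILES is read as the (2R,3S)-trans isomer; lactol 8 and diol 12 are carried as epimer mixtures at the carbinol carbon, which is reset in step 8.

## Route

Step 1
Reactants: 1 ethyl (S)-lactate; 2 4-iodo-2-methoxyphenol
Product: 3 ethyl (R)-2-(4-iodo-2-methoxyphenoxy)propanoate
Conditions: PPh3, DIAD, THF, 0 °C → rt
Reagents that add atoms: none
Why: Mitsunobu reaction; SN2 displacement of the activated lactate hydroxyl by the phenoxide inverts the carbinol carbon, so (S)-lactate gives the (R)-aryl ether without racemisation.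

Step 2
Reactants: 3 ethyl (R)-2-(4-iodo-2-methoxyphenoxy)propanoate
Product: 5 ethyl (R,E)-4-(4-iodo-2-methoxyphenoxy)pent-2-enoate, via aldehyde 4 (not isolated)
Conditions: DIBAL-H (1.05 eq), CH2Cl2, −78 °C; then (EtO)2P(O)CH2CO2Et/NaH in THF, −78 °C → rt
Reagents that add atoms: triethyl phosphonoacetate, CCOC(=O)CP(=O)(OCC)OCC
Why: the chelated aluminium hemiacetal from DIBAL reduction releases aldehyde 4 only as the phosphonate anion arrives, so the Horner–Wadsworth–Emmons olefination gives the E-enoate before the α-aryloxy aldehyde can epimerise.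

Step 3
Reactants: 5 ethyl (R,E)-4-(4-iodo-2-methoxyphenoxy)pent-2-enoate
Product: 6 (R,E)-4-(4-iodo-2-methoxyphenoxy)pent-2-en-1-ol
Conditions: DIBAL-H (2.3 eq), CH2Cl2, −78 °C; Rochelle salt work-up
Reagents that add atoms: none
Why: DIBAL 1,2-reduction of the enoate gives the E-allylic alcohol and leaves the aryl iodide, the ether and the stereocentre untouched.

Step 4
Reactants: 6 (R,E)-4-(4-iodo-2-methoxyphenoxy)pent-2-en-1-ol
Product: 7 (S,E)-2-(2-hydroxy-5-iodo-3-methoxyphenyl)pent-3-en-1-ol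
Conditions: PhNEt2, 180 °C, sealed tube, Ar, ca. 6 h (stop at full conversion)
Reagents that add atoms: none
Why: aromatic Claisen rearrangement ([3,3]-sigmatropic) through a chair transition state with the methyl pseudo-equatorial moves the chirality from the C–O carbon to the new benzylic C–C carbon (R-ether → S-centre, E-propenyl); only one ortho position is open because the other carries OMe and the para position carries iodine.

Step 5
Reactants: 7 (S,E)-2-(2-hydroxy-5-iodo-3-methoxyphenyl)pent-3-en-1-ol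
Product: 8 (3S)-3-(hydroxymethyl)-5-iodo-7-methoxy-2,3-dihydro-1-benzofuran-2-ol (anomer mixture, used crude)
Conditions: O3 (1.0 eq, indicator), CH2Cl2, −78 °C; then PPh3, −78 °C → rt
Reagents that add atoms: ozone, [O-][O+]=O
Why: ozonolysis cleaves the E-alkene much faster than the iodoguaiacol ring, and the aldehyde is trapped at once by the ortho-phenol as the lactol, which shields the α-aryl stereocentre from enolisation.

Step 6
Reactants: 9 4-bromo-2-methoxyphenol
Product: 10 (4-bromo-2-methoxyphenoxy)(tert-butyl)dimethylsilane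
Conditions: TBSCl, imidazole, DMF, rt
Reagents that add atoms: tert-butyldimethylsilyl chloride, CC(C)(C)[Si](C)(C)Cl
Why: standard silylation masks the acidic phenol before Grignard formation.

Step 7
Reactants: 8 (3S)-3-(hydroxymethyl)-5-iodo-7-methoxy-2,3-dihydro-1-benzofuran-2-ol; 10 (4-bromo-2-methoxyphenoxy)(tert-butyl)dimethylsilane
Product: 12 (2S)-1-[4-(tert-butyldimethylsilyloxy)-3-methoxyphenyl]-2-(2-hydroxy-5-iodo-3-methoxyphenyl)propane-1,3-diol (C1 epimers), via aryl Grignard reagent 11 (not isolated)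
Conditions: 10, Mg, THF, 40 °C; then 8 added to 3.5 eq of 11, THF, −40 → 0 °C; aq NH4Cl
Reagents that add atoms: none
Why: excess aryl Grignard deprotonates and opens the lactol to the aldehyde phenoxide and then adds (Grignard addition) faster than enolisation at low temperature, without exchanging with the aryl iodide; the new carbinol configuration does not matter because it is reset in step 8.

Step 8
Reactants: 12 (2S)-1-[4-(tert-butyldimethylsilyloxy)-3-methoxyphenyl]-2-(2-hydroxy-5-iodo-3-methoxyphenyl)propane-1,3-diol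
Product: 14 4-[(2R,3S)-3-(hydroxymethyl)-5-iodo-7-methoxy-2,3-dihydro-1-benzofuran-2-yl]-2-methoxyphenol, via desilylated tetraol 13 (not isolated)
Conditions: TBAF (1.1 eq), THF, 0 °C; then TsOH·H2O (2.5 eq), THF (0.02 M), rt
Reagents that add atoms: none
Why: fluoride frees the para-phenol and acid then ionises the p-hydroxybenzylic alcohol to a quinone-methide-type cation that the ortho-phenol captures 5-exo (SN1 cycloetherification) anti to the C3 CH2OH; the reversible closure gives the favoured 2,3-trans ring, so C3 (S) dictates C2 (R).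

Step 9
Reactants: 14 4-[(2R,3S)-3-(hydroxymethyl)-5-iodo-7-methoxy-2,3-dihydro-1-benzofuran-2-yl]-2-methoxyphenol
Product: 15 [(2R,3S)-2-(4-hydroxy-3-methoxyphenyl)-5-iodo-7-methoxy-2,3-dihydro-1-benzofuran-3-yl]methyl 3-methylbutanoate
Conditions: 3-methylbutanoic acid (1.5 eq), PPh3, DIAD, THF, 0 °C → rt
Reagents that add atoms: 3-methylbutanoic acid, CC(C)CC(=O)O
Why: in a Mitsunobu esterification only the aliphatic alcohol is activated as an alkoxyphosphonium and the carboxylate outcompetes the phenol as nucleophile, so the primary OH is acylated selectively and no stereocentre is involved.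

Step 10
Reactants: 15 [(2R,3S)-2-(4-hydroxy-3-methoxyphenyl)-5-iodo-7-methoxy-2,3-dihydro-1-benzofuran-3-yl]methyl 3-methylbutanoate
Product: 16 [(2R,3S)-2-(4-hydroxy-3-methoxyphenyl)-7-methoxy-5-[(E)-3-oxoprop-1-enyl]-2,3-dihydro-1-benzofuran-3-yl]methyl 3-methylbutanoate (target)
Conditions: acrolein (4 eq), Pd(OAc)2 (5 mol%), NaHCO3 (2.5 eq), n-Bu4NCl (1 eq), DMF, 50 °C
Reagents that add atoms: acrolein, C=CC=O
Why: Mizoroki–Heck reaction under ligand-free Jeffery conditions; oxidative addition to the aryl iodide, syn-insertion of acrolein and syn-β-hydride elimination give the E-enal, while bicarbonate is too weak to disturb the phenol, the ester or the benzylic ether.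

## Compound list

1 | ethyl (S)-lactate | C[C@H](O)C(=O)OCC | starting material
2 | 4-iodo-2-methoxyphenol | COc1cc(I)ccc1O | starting material
3 | ethyl (R)-2-(4-iodo-2-methoxyphenoxy)propanoate | C[C@@H](Oc1ccc(I)cc1OC)C(=O)OCC | intermediate
4 | (R)-2-(4-iodo-2-methoxyphenoxy)propanal | C[C@@H](Oc1ccc(I)cc1OC)C=O | intermediate
5 | ethyl (R,E)-4-(4-iodo-2-methoxyphenoxy)pent-2-enoate | C[C@@H](Oc1ccc(I)cc1OC)/C=C/C(=O)OCC | intermediate
6 | (R,E)-4-(4-iodo-2-methoxyphenoxy)pent-2-en-1-ol | C[C@@H](Oc1ccc(I)cc1OC)/C=C/CO | intermediate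
7 | (S,E)-2-(2-hydroxy-5-iodo-3-methoxyphenyl)pent-3-en-1-ol | C/C=C/[C@H](CO)c1cc(I)cc(OC)c1O | intermediate
8 | (3S)-3-(hydroxymethyl)-5-iodo-7-methoxy-2,3-dihydro-1-benzofuran-2-ol (anomer mixture) | OC1Oc2c(OC)cc(I)cc2[C@H]1CO | intermediate
9 | 4-bromo-2-methoxyphenol | COc1cc(Br)ccc1O | starting material
10 | (4-bromo-2-methoxyphenoxy)(tert-butyl)dimethylsilane | COc1cc(Br)ccc1O[Si](C)(C)C(C)(C)C | intermediate
11 | [4-(tert-butyldimethylsilyloxy)-3-methoxyphenyl]magnesium bromide | COc1cc([Mg]Br)ccc1O[Si](C)(C)C(C)(C)C | intermediate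
12 | (2S)-1-[4-(tert-butyldimethylsilyloxy)-3-methoxyphenyl]-2-(2-hydroxy-5-iodo-3-methoxyphenyl)propane-1,3-diol (C1 epimers) | COc1cc(C(O)[C@H](CO)c2cc(I)cc(OC)c2O)ccc1O[Si](C)(C)C(C)(C)C | intermediate
13 | (2S)-1-(4-hydroxy-3-methoxyphenyl)-2-(2-hydroxy-5-iodo-3-methoxyphenyl)propane-1,3-diol (C1 epimers) | COc1cc(C(O)[C@H](CO)c2cc(I)cc(OC)c2O)ccc1O | intermediate
14 | 4-[(2R,3S)-3-(hydroxymethyl)-5-iodo-7-methoxy-2,3-dihydro-1-benzofuran-2-yl]-2-methoxyphenol | COc1cc([C@@H]2Oc3c(OC)cc(I)cc3[C@H]2CO)ccc1O | intermediate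
15 | [(2R,3S)-2-(4-hydroxy-3-methoxyphenyl)-5-iodo-7-methoxy-2,3-dihydro-1-benzofuran-3-yl]methyl 3-methylbutanoate | COc1cc([C@@H]2Oc3c(OC)cc(I)cc3[C@H]2COC(=O)CC(C)C)ccc1O | intermediate
16 | [(2R,3S)-2-(4-hydroxy-3-methoxyphenyl)-7-methoxy-5-[(E)-3-oxoprop-1-enyl]-2,3-dihydro-1-benzofuran-3-yl]methyl 3-methylbutanoate | COc1cc([C@@H]2Oc3c(OC)cc(/C=C/C=O)cc3[C@H]2COC(=O)CC(C)C)ccc1O | target

## Step count and risks

Total steps: 10 (nine in the main line plus step 6 for the silyl ether). Longest linear sequence: 9 steps (steps 1–5 and 7–10).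

**Step 4 (Claisen).** The minor chair with the methyl axial gives the Z-alkene with the opposite configuration at C3. After ozonolysis this becomes the enantiomer, so the ee of 7 is expected to be roughly 90% rather than complete. Over-heating also invites abnormal Claisen and retro-ene cleavage.
Fallback, setting out from 2 and returning at 7: couple 2 under Mitsunobu conditions with bought methyl (R)-lactate F1 to give methyl (S)-2-(4-iodo-2-methoxyphenoxy)propanoate F2. Reduce with DIBAL-H at −78 °C to (S)-2-(4-iodo-2-methoxyphenoxy)propanal F3 and, in the same pot, run a Z-selective Ando olefination (ethyl 2-(diphenoxyphosphoryl)acetate, NaH) to ethyl (S,Z)-4-(4-iodo-2-methoxyphenoxy)pent-2-enoate F4, purified free of E-isomer. DIBAL-H reduction gives (S,Z)-4-(4-iodo-2-methoxyphenoxy)pent-2-en-1-ol F5. Its Claisen rearrangement (PhNEt2, 190 °C) gives the same 7, because in the Z-series the methyl-axial chair suffers a 1,3-diaxial clash with the axial CH2OH and only one transition state remains.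

**Step 7 (Grignard addition to the lactol).** The lactol must open under basic conditions near 0 °C, where the α-aryl aldehyde can enolise (loss of ee) or lose the β-oxygen. Three equivalents of 11 are also consumed.
Fallback, setting out from 7 and returning at 14: silylate both hydroxyls of 7 (TBSCl, imidazole, DMF) to the bis-silyl ether tert-butyl{[(S,E)-2-[2-(tert-butyldimethylsilyloxy)-5-iodo-3-methoxyphenyl]pent-3-en-1-yl]oxy}dimethylsilane F6. Ozonolysis (O3; PPh3) gives the discrete aldehyde (2S)-3-(tert-butyldimethylsilyloxy)-2-[2-(tert-butyldimethylsilyloxy)-5-iodo-3-methoxyphenyl]propanal F7, used crude. Add only 1.2 eq of 11 at −78 °C, where addition outruns enolisation and the β-silyloxy group is a poor leaving group, to give the tris-silylated alcohol (2S)-3-(tert-butyldimethylsilyloxy)-2-[2-(tert-butyldimethylsilyloxy)-5-iodo-3-methoxyphenyl]-1-[4-(tert-butyldimethylsilyloxy)-3-methoxyphenyl]propan-1-ol F8. TBAF (3.5 eq) then TsOH·H2O passes through 13 and closes to 14.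

**Step 9 (esterification beside a free phenol).** The phenol may be alkylated or acylated in competition with the primary alcohol.
Fallback, setting out from 12 and returning at 15: cyclise 12 with catalytic TsOH in CH2Cl2 at 0 °C without fluoride, keeping the silyl group, to tert-butyl{4-[(2R,3S)-3-(hydroxymethyl)-5-iodo-7-methoxy-2,3-dihydro-1-benzofuran-2-yl]-2-methoxyphenoxy}dimethylsilane F9. Acylate its only free hydroxyl with 3-methylbutanoyl chloride/pyridine/DMAP to [(2R,3S)-2-[4-(tert-butyldimethylsilyloxy)-3-methoxyphenyl]-5-iodo-7-methoxy-2,3-dihydro-1-benzofuran-3-yl]methyl 3-methylbutanoate F10. Remove the silyl group with TBAF/AcOH in THF at 0 °C to reach 15.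

## Further compounds

F1 | step 4 | methyl (R)-lactate (bought) | C[C@@H](O)C(=O)OC
F2 | step 4 | methyl (S)-2-(4-iodo-2-methoxyphenoxy)propanoate | C[C@H](Oc1ccc(I)cc1OC)C(=O)OC
F3 | step 4 | (S)-2-(4-iodo-2-methoxyphenoxy)propanal | C[C@H](Oc1ccc(I)cc1OC)C=O
F4 | step 4 | ethyl (S,Z)-4-(4-iodo-2-methoxyphenoxy)pent-2-enoate | C[C@H](Oc1ccc(I)cc1OC)/C=C\C(=O)OCC
F5 | step 4 | (S,Z)-4-(4-iodo-2-methoxyphenoxy)pent-2-en-1-ol | C[C@H](Oc1ccc(I)cc1OC)/C=C\CO
F6 | step 7 | tert-butyl{[(S,E)-2-[2-(tert-butyldimethylsilyloxy)-5-iodo-3-methoxyphenyl]pent-3-en-1-yl]oxy}dimethylsilane | C/C=C/[C@H](CO[Si](C)(C)C(C)(C)C)c1cc(I)cc(OC)c1O[Si](C)(C)C(C)(C)C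
F7 | step 7 | (2S)-3-(tert-butyldimethylsilyloxy)-2-[2-(tert-butyldimethylsilyloxy)-5-iodo-3-methoxyphenyl]propanal | O=C[C@H](CO[Si](C)(C)C(C)(C)C)c1cc(I)cc(OC)c1O[Si](C)(C)C(C)(C)C
F8 | step 7 | (2S)-3-(tert-butyldimethylsilyloxy)-2-[2-(tert-butyldimethylsilyloxy)-5-iodo-3-methoxyphenyl]-1-[4-(tert-butyldimethylsilyloxy)-3-methoxyphenyl]propan-1-ol (C1 epimers) | COc1cc(C(O)[C@H](CO[Si](C)(C)C(C)(C)C)c2cc(I)cc(OC)c2O[Si](C)(C)C(C)(C)C)ccc1O[Si](C)(C)C(C)(C)C
F9 | step 9 | tert-butyl{4-[(2R,3S)-3-(hydroxymethyl)-5-iodo-7-methoxy-2,3-dihydro-1-benzofuran-2-yl]-2-methoxyphenoxy}dimethylsilane | COc1cc([C@@H]2Oc3c(OC)cc(I)cc3[C@H]2CO)ccc1O[Si](C)(C)C(C)(C)C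
F10 | step 9 | [(2R,3S)-2-[4-(tert-butyldimethylsilyloxy)-3-methoxyphenyl]-5-iodo-7-methoxy-2,3-dihydro-1-benzofuran-3-yl]methyl 3-methylbutanoate | COc1cc([C@@H]2Oc3c(OC)cc(I)cc3[C@H]2COC(=O)CC(C)C)ccc1O[Si](C)(C)C(C)(C)C
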